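**Retrosynthetic overview** (chain carbons C1–C15: C1≡C2, C3–Br, ring A = C4–O–C7 with C6–OAc, ring B = C9–O–C12 with C10–Br, C13–Br; target = 3S,4R,6R,7R,9S,10S,12S,13R)

1. Target ⇒ C3 propargylic alcohol 17 (Appel, inversion) ⇒ ring-A aldehyde 15 + ethynylmagnesium bromide.
2. Ring A (formed second) ⇒ anti-bromohydrin/anti-1,3-diol 12 by 5-exo-tet etherification with inversion at C7 ⇒ aldehyde 8 by enamine α-bromination, Cornforth aldol with 1,1-dimethoxyacetone and anti reduction.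
3. Ring B (formed first) ⇒ (Z)-homoallylic bromohydrin 6 by a 5-endo bromoetherification that makes C9–O and C10–Br together.
4. 6 ⇒ bromohydrin 4 + pent-4-enenitrile (Z-selective cross-metathesis); 4 ⇒ butanal + allyl boronate by enamine-catalysed α-bromination/allylboration.
5. Stereocentres are set in the order C13, C12, C9/C10 (ring B), C7, C6, C4 (ring A), C3.

Assumption: with 2,5-diphenylpyrrolidine the bromine enters anti to the phenyl group that flanks the enamine, so the (2R,5R) amine gives (S)-2-bromoaldehydes and the (2S,5S) amine the (R) series; if the sense is the reverse, the catalyst enantiomers of steps 1 and 5 are exchanged.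

**Step 1**
Reactants: 1 butanal; 2 allylboronic acid pinacol ester
Product: 4 (4S,5R)-5-bromohept-1-en-4-ol, via (2R)-2-bromobutanal 3 (not isolated)
Conditions: (2S,5S)-2,5-diphenylpyrrolidine (10 mol%), PhCO2H (10 mol%), 4,4-dibromo-2,6-di-tert-butylcyclohexa-2,5-dien-1-one (1.0 equiv), CH2Cl2/pentane 1:1, −40 °C, 2 h; then 2 (1.5 equiv), (PhO)2P(O)OH (20 mol%), −40 °C, 8 h; pH 7 buffer
Reagents that add atoms: 4,4-dibromo-2,6-di-tert-butylcyclohexa-2,5-dien-1-one, O=C1C(C(C)(C)C)=CC(Br)(Br)C=C1C(C)(C)C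
Why: Enamine-catalysed α-bromination sets C13 by catalyst control, and the labile bromoaldehyde is trapped cold by Brønsted-acid-accelerated allylboration through a chair transition state under Cornforth control, which gives the 1,2-anti bromohydrin (C12).

**Step 2**
Reactants: 4 (4S,5R)-5-bromohept-1-en-4-ol; 5 pent-4-enenitrile
Product: 6 (4Z,7S,8R)-8-bromo-7-hydroxydec-4-enenitrile
Conditions: 5 (4 equiv), cyclometalated Z-selective ruthenium catalyst Ru(NO3)(C25H35N2)(=CH-C6H4-2-O-i-Pr) (C35H47N3O4Ru, N-1-adamantyl/N'-2,6-diisopropylphenyl NHC; 5 mol%), THF, 35 °C, static vacuum, 12 h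
Reagents that add atoms: none
Why: Z-selective olefin cross-metathesis of two unhindered terminal alkenes, in which the cyclometalated NHC enforces syn-substituted metallacyclobutanes so that the cis alkene is released; no stereocentre is touched.

**Step 3**
Reactants: 6 (4Z,7S,8R)-8-bromo-7-hydroxydec-4-enenitrile
Product: 7 3-[(2S,3S,5S)-3-bromo-5-[(1R)-1-bromopropyl]oxolan-2-yl]propanenitrile
Conditions: NBS (1.1 equiv), Ph3P=S (10 mol%), CH2Cl2/1,1,1,3,3,3-hexafluoropropan-2-ol 4:1, −20 °C, dark, 4 h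
Reagents that add atoms: N-bromosuccinimide, O=C1CCC(=O)N1Br
Why: Proposed new method: a Lewis-base-catalysed 5-endo bromoetherification of a (Z)-homoallylic vicinal bromohydrin, in which Ph3P=S–Br+ transfers Br+ reversibly to either alkene face and the product-determining step is anti attack of the C12 hydroxyl on C9 through an envelope with the 1-bromopropyl group pseudo-equatorial, which places the C10 bromine cis to that group while the Z geometry forces the cyanoethyl arm on C9 cis to bromine, so the all-cis ring B (9S,10S) results; 4-exo closure is not competitive, the fluorinated alcohol slows capture of the bromiranium ion by succinimide, and the base-free medium keeps the bromohydrin from closing to an epoxide; the closest known reaction types are the 5-endo iodoetherification of (Z)-homoallylic alcohols with iodine/NaHCO3, which gives all-cis 3-iodotetrahydrofurans, and Lewis-base-catalysed 5-exo and 6-endo bromoetherification.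

**Step 4**
Reactants: 7 3-[(2S,3S,5S)-3-bromo-5-[(1R)-1-bromopropyl]oxolan-2-yl]propanenitrile
Product: 8 3-[(2S,3S,5S)-3-bromo-5-[(1R)-1-bromopropyl]oxolan-2-yl]propanal
Conditions: i-Bu2AlH (1.2 equiv), CH2Cl2, −78 °C, 1 h; then 1 M aq. HCl, 0 °C
Reagents that add atoms: water, O
Why: Partial hydride reduction of the nitrile stops at the N-aluminoimine, which is hydrolysed to the aldehyde on work-up; secondary bromides and the ether are inert to i-Bu2AlH at −78 °C.

**Step 5**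
Reactants: 8 3-[(2S,3S,5S)-3-bromo-5-[(1R)-1-bromopropyl]oxolan-2-yl]propanal; 9 1,1-dimethoxypropan-2-one
Product: 11 (4R,5S)-5-bromo-6-[(2S,3S,5S)-3-bromo-5-[(1R)-1-bromopropyl]oxolan-2-yl]-4-hydroxy-1,1-dimethoxyhexan-2-one, via ring-B α-bromoaldehyde 10 (not isolated)
Conditions: (2R,5R)-2,5-diphenylpyrrolidine (20 mol%), PhCO2H (20 mol%), 4,4-dibromo-2,6-di-tert-butylcyclohexa-2,5-dien-1-one (1.05 equiv), CH2Cl2/pentane 1:1, −40 °C, 3 h; cold transfer into the lithium enolate of 9 (3.5 equiv; LiN(i-Pr)2, THF, −78 °C), 15 min; AcOH, −78 °C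
Reagents that add atoms: 4,4-dibromo-2,6-di-tert-butylcyclohexa-2,5-dien-1-one, O=C1C(C(C)(C)C)=CC(Br)(Br)C=C1C(C)(C)C
Why: A second enamine α-bromination sets C7 as the (S)-bromide under catalyst control, and the kinetic lithium-enolate aldol addition follows the Cornforth model to give the 1,2-anti bromohydrin (C6 R), with excess enolate absorbing the acidic by-products.

**Step 6**
Reactants: 11 (4R,5S)-5-bromo-6-[(2S,3S,5S)-3-bromo-5-[(1R)-1-bromopropyl]oxolan-2-yl]-4-hydroxy-1,1-dimethoxyhexan-2-one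
Product: 12 (2R,4R,5S)-5-bromo-6-[(2S,3S,5S)-3-bromo-5-[(1R)-1-bromopropyl]oxolan-2-yl]-1,1-dimethoxyhexane-2,4-diol
Conditions: Me4NBH(OAc)3 (5 equiv), MeCN/AcOH 1:1, −35 → −20 °C, 16 h; pH 7 work-up
Reagents that add atoms: none
Why: Evans–Saksena reduction, in which the C6 hydroxyl binds boron and delivers hydride intramolecularly through a chair, giving the 1,3-anti diol (C4 R).

**Step 7**
Reactants: 12 (2R,4R,5S)-5-bromo-6-[(2S,3S,5S)-3-bromo-5-[(1R)-1-bromopropyl]oxolan-2-yl]-1,1-dimethoxyhexane-2,4-diol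
Product: 13 (2R,3R,5R)-2-{[(2S,3S,5S)-3-bromo-5-[(1R)-1-bromopropyl]oxolan-2-yl]methyl}-5-(dimethoxymethyl)oxolan-3-ol
Conditions: MeOH/0.5 M NaOAc–AcOH buffer (pH 5) 1:1, 60 °C, 3 h
Reagents that add atoms: none
Why: 5-exo-tet intramolecular etherification, in which the C4 hydroxyl displaces the C7 bromide with inversion (C7 becomes R) so that the anti-bromohydrin/anti-diol array gives the all-cis ring A; intramolecularity makes this bromide react far faster than the two ring-B bromides, and pH 5 keeps the acetal intact and the bromohydrin from closing to an epoxide.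

**Step 8**
Reactants: 13 (2R,3R,5R)-2-{[(2S,3S,5S)-3-bromo-5-[(1R)-1-bromopropyl]oxolan-2-yl]methyl}-5-(dimethoxymethyl)oxolan-3-ol
Product: 14 (2R,3R,5R)-2-{[(2S,3S,5S)-3-bromo-5-[(1R)-1-bromopropyl]oxolan-2-yl]methyl}-5-(dimethoxymethyl)oxolan-3-yl acetate
Conditions: Ac2O, pyridine, DMAP (5 mol%), CH2Cl2, 0 °C → rt
Reagents that add atoms: acetic anhydride, CC(=O)OC(C)=O
Why: Nucleophile-catalysed acylation of the only free hydroxyl (C6), with no change at any stereocentre.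

**Step 9**
Reactants: 14 (2R,3R,5R)-2-{[(2S,3S,5S)-3-bromo-5-[(1R)-1-bromopropyl]oxolan-2-yl]methyl}-5-(dimethoxymethyl)oxolan-3-yl acetate
Product: 15 (2R,3R,5R)-2-{[(2S,3S,5S)-3-bromo-5-[(1R)-1-bromopropyl]oxolan-2-yl]methyl}-5-formyloxolan-3-yl acetate
Conditions: TFA/H2O 4:1, CH2Cl2, 0 °C → rt, 2 h; used crude
Reagents that add atoms: water, O
Why: Acid-catalysed acetal hydrolysis, to which the acetate, ethers and bromides are stable; the α-alkoxy aldehyde is used at once to avoid epimerisation at C4.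

**Step 10**
Reactants: 15 (2R,3R,5R)-2-{[(2S,3S,5S)-3-bromo-5-[(1R)-1-bromopropyl]oxolan-2-yl]methyl}-5-formyloxolan-3-yl acetate; 16 ethynylmagnesium bromide
Product: 17 (2R,3R,5R)-2-{[(2S,3S,5S)-3-bromo-5-[(1R)-1-bromopropyl]oxolan-2-yl]methyl}-5-[(1R)-1-hydroxyprop-2-yn-1-yl]oxolan-3-yl acetate
Conditions: MgBr2·OEt2 (2 equiv), CH2Cl2, −78 °C, 15 min; then HC≡CMgBr (0.5 M in THF, 3 equiv), −78 °C, 1 h; AcOH, −78 °C
Reagents that add atoms: none
Why: Cram-chelate addition, in which magnesium bridges the aldehyde and ring-A oxygens and the acetylide adds to the less hindered face to give the 1,2-syn (threo) propargylic alcohol (C3 R); the aldehyde reacts far faster than the acetate at −78 °C.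

**Step 11**
Reactants: 17 (2R,3R,5R)-2-{[(2S,3S,5S)-3-bromo-5-[(1R)-1-bromopropyl]oxolan-2-yl]methyl}-5-[(1R)-1-hydroxyprop-2-yn-1-yl]oxolan-3-yl acetate
Product: 18 (2R,3R,5R)-2-{[(2S,3S,5S)-3-bromo-5-[(1R)-1-bromopropyl]oxolan-2-yl]methyl}-5-[(1S)-1-bromoprop-2-yn-1-yl]oxolan-3-yl acetate
Conditions: CBr4 (1.5 equiv), PPh3 (1.6 equiv), CH2Cl2, −20 → 0 °C, 1 h
Reagents that add atoms: tetrabromomethane, BrC(Br)(Br)Br
Why: Appel reaction, in which bromide displaces the alkoxyphosphonium group by SN2 and inverts C3 to S; low temperature and short time suppress SN2' bromoallene formation and bromide-induced epimerisation.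

**Compound list**

1 | butanal | CCCC=O | starting material
2 | allylboronic acid pinacol ester (2-allyl-4,4,5,5-tetramethyl-1,3,2-dioxaborolane) | C=CCB1OC(C)(C)C(C)(C)O1 | starting material
3 | (2R)-2-bromobutanal | O=C[C@H](Br)CC | intermediate
4 | (4S,5R)-5-bromohept-1-en-4-ol | C=CC[C@H](O)[C@H](Br)CC | intermediate
5 | pent-4-enenitrile | C=CCCC#N | starting material
6 | (4Z,7S,8R)-8-bromo-7-hydroxydec-4-enenitrile | N#CCC/C=C\C[C@H](O)[C@H](Br)CC | intermediate
7 | 3-[(2S,3S,5S)-3-bromo-5-[(1R)-1-bromopropyl]oxolan-2-yl]propanenitrile | N#CCC[C@@H]1O[C@H]([C@H](Br)CC)C[C@@H]1Br | intermediate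
8 | 3-[(2S,3S,5S)-3-bromo-5-[(1R)-1-bromopropyl]oxolan-2-yl]propanal | O=CCC[C@@H]1O[C@H]([C@H](Br)CC)C[C@@H]1Br | intermediate
9 | 1,1-dimethoxypropan-2-one | CC(=O)C(OC)OC | starting material
10 | (2S)-2-bromo-3-[(2S,3S,5S)-3-bromo-5-[(1R)-1-bromopropyl]oxolan-2-yl]propanal | O=C[C@@H](Br)C[C@@H]1O[C@H]([C@H](Br)CC)C[C@@H]1Br | intermediate
11 | (4R,5S)-5-bromo-6-[(2S,3S,5S)-3-bromo-5-[(1R)-1-bromopropyl]oxolan-2-yl]-4-hydroxy-1,1-dimethoxyhexan-2-one | COC(OC)C(=O)C[C@@H](O)[C@@H](Br)C[C@@H]1O[C@H]([C@H](Br)CC)C[C@@H]1Br | intermediate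
12 | (2R,4R,5S)-5-bromo-6-[(2S,3S,5S)-3-bromo-5-[(1R)-1-bromopropyl]oxolan-2-yl]-1,1-dimethoxyhexane-2,4-diol | COC(OC)[C@H](O)C[C@@H](O)[C@@H](Br)C[C@@H]1O[C@H]([C@H](Br)CC)C[C@@H]1Br | intermediate
13 | (2R,3R,5R)-2-{[(2S,3S,5S)-3-bromo-5-[(1R)-1-bromopropyl]oxolan-2-yl]methyl}-5-(dimethoxymethyl)oxolan-3-ol | COC(OC)[C@H]1C[C@@H](O)[C@@H](C[C@@H]2O[C@H]([C@H](Br)CC)C[C@@H]2Br)O1 | intermediate
14 | (2R,3R,5R)-2-{[(2S,3S,5S)-3-bromo-5-[(1R)-1-bromopropyl]oxolan-2-yl]methyl}-5-(dimethoxymethyl)oxolan-3-yl acetate | COC(OC)[C@H]1C[C@@H](OC(C)=O)[C@@H](C[C@@H]2O[C@H]([C@H](Br)CC)C[C@@H]2Br)O1 | intermediate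
15 | (2R,3R,5R)-2-{[(2S,3S,5S)-3-bromo-5-[(1R)-1-bromopropyl]oxolan-2-yl]methyl}-5-formyloxolan-3-yl acetate | O=C[C@H]1C[C@@H](OC(C)=O)[C@@H](C[C@@H]2O[C@H]([C@H](Br)CC)C[C@@H]2Br)O1 | intermediate
16 | ethynylmagnesium bromide | C#C[Mg]Br | starting material
17 | (2R,3R,5R)-2-{[(2S,3S,5S)-3-bromo-5-[(1R)-1-bromopropyl]oxolan-2-yl]methyl}-5-[(1R)-1-hydroxyprop-2-yn-1-yl]oxolan-3-yl acetate | C#C[C@@H](O)[C@H]1C[C@@H](OC(C)=O)[C@@H](C[C@@H]2O[C@H]([C@H](Br)CC)C[C@@H]2Br)O1 | intermediate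
18 | (2R,3R,5R)-2-{[(2S,3S,5S)-3-bromo-5-[(1R)-1-bromopropyl]oxolan-2-yl]methyl}-5-[(1S)-1-bromoprop-2-yn-1-yl]oxolan-3-yl acetate | C#C[C@H](Br)[C@H]1C[C@@H](OC(C)=O)[C@@H](C[C@@H]2O[C@H]([C@H](Br)CC)C[C@@H]2Br)O1 | target

**Totals**

Total step count: 11. Longest linear sequence: 11 (butanal to 18; compounds 2, 5, 9 and 16 are bought).

**The three steps most likely to fail**

Step 3 (the proposed new step). The 5-endo closure may be slow because the hydroxyl is deactivated by the neighbouring bromine, or may give the 2,5-trans ring. The fallback uses known chemistry only, sets out from 4 and returns at 7, so it also bypasses the Z-selective metathesis of step 2. Silylation of 4 (Et3SiCl, imidazole, CH2Cl2) gives {[(4S,5R)-5-bromohept-1-en-4-yl]oxy}(triethyl)silane F1. E-selective cross-metathesis of this with 5 (second-generation Hoveyda–Grubbs catalyst, C31H38Cl2N2ORu, CH2Cl2, 40 °C) gives (4E,7S,8R)-8-bromo-7-[(triethylsilyl)oxy]dec-4-enenitrile F2. Shi epoxidation (D-fructose-derived ketone, Oxone (2KHSO5·KHSO4·K2SO4), K2CO3 buffer pH 10.5, MeCN/dimethoxymethane, 0 °C) sets the epoxide by reagent control while the silyl ether shields the base-labile bromohydrin, giving 3-[(2R,3R)-3-[(2S,3R)-3-bromo-2-[(triethylsilyl)oxy]pentyl]oxiran-2-yl]propanenitrile F3. Camphorsulfonic acid in CH2Cl2/MeOH removes the silyl group and triggers the 5-endo epoxide opening with inversion at C9 to 3-[(2S,3R,5S)-5-[(1R)-1-bromopropyl]-3-hydroxyoxolan-2-yl]propanenitrile F4. Deoxybromination with inversion at C10 (CBr4, (n-C8H17)3P, toluene, 70 °C) then gives 7.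

Step 5. The α-bromoaldehyde 10 may racemise, eliminate or be enolised before the enolate adds. The fallback sets out from 8 and returns at 13, using the isolable chloro series. Chlorination of 8 (NCS, (2R,5R)-2,5-diphenylpyrrolidine, CH2Cl2, rt, filtration) gives (2S)-3-[(2S,3S,5S)-3-bromo-5-[(1R)-1-bromopropyl]oxolan-2-yl]-2-chloropropanal F5. Addition of F5 to the lithium enolate of 9 (THF, −78 °C) gives the anti-chlorohydrin (4R,5S)-6-[(2S,3S,5S)-3-bromo-5-[(1R)-1-bromopropyl]oxolan-2-yl]-5-chloro-4-hydroxy-1,1-dimethoxyhexan-2-one F6. Me4NBH(OAc)3 reduction gives (2R,4R,5S)-6-[(2S,3S,5S)-3-bromo-5-[(1R)-1-bromopropyl]oxolan-2-yl]-5-chloro-1,1-dimethoxyhexane-2,4-diol F7. Ring closure of F7 in MeOH/pH 5 NaOAc–AcOH buffer needs about 100 °C (sealed tube) and gives 13. This is held as the fallback and not the main line because the hotter closure is expected to cost some of the two ring-B bromides by solvolysis.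

Step 10. Chelation control at a hindered tetrahydrofuran aldehyde with an alkynyl Grignard reagent is often modest, so the C3 epimer ratio may be poor. The fallback sets out from 15 and returns at 17. Addition of 16 without the chelating additive (THF, −78 °C) gives 17 mixed with its epimer (2R,3R,5R)-2-{[(2S,3S,5S)-3-bromo-5-[(1R)-1-bromopropyl]oxolan-2-yl]methyl}-5-[(1S)-1-hydroxyprop-2-yn-1-yl]oxolan-3-yl acetate F8. Dess–Martin periodinane (CH2Cl2, NaHCO3) converts both into the ynone (2R,3R,5R)-2-{[(2S,3S,5S)-3-bromo-5-[(1R)-1-bromopropyl]oxolan-2-yl]methyl}-5-(prop-2-ynoyl)oxolan-3-yl acetate F9. Reagent-controlled reduction with (S)-2-methyl-CBS-oxazaborolidine and catecholborane (toluene, −78 °C), in which the alkynyl group acts as the small substituent, gives 17.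

**Further compounds**

F1 | step 3 | {[(4S,5R)-5-bromohept-1-en-4-yl]oxy}(triethyl)silane | C=CC[C@H](O[Si](CC)(CC)CC)[C@H](Br)CC
F2 | step 3 | (4E,7S,8R)-8-bromo-7-[(triethylsilyl)oxy]dec-4-enenitrile | N#CCC/C=C/C[C@H](O[Si](CC)(CC)CC)[C@H](Br)CC
F3 | step 3 | 3-[(2R,3R)-3-[(2S,3R)-3-bromo-2-[(triethylsilyl)oxy]pentyl]oxiran-2-yl]propanenitrile | N#CCC[C@H]1O[C@@H]1C[C@H](O[Si](CC)(CC)CC)[C@H](Br)CC
F4 | step 3 | 3-[(2S,3R,5S)-5-[(1R)-1-bromopropyl]-3-hydroxyoxolan-2-yl]propanenitrile | N#CCC[C@@H]1O[C@H]([C@H](Br)CC)C[C@H]1O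
F5 | step 5 | (2S)-3-[(2S,3S,5S)-3-bromo-5-[(1R)-1-bromopropyl]oxolan-2-yl]-2-chloropropanal | O=C[C@@H](Cl)C[C@@H]1O[C@H]([C@H](Br)CC)C[C@@H]1Br
F6 | step 5 | (4R,5S)-6-[(2S,3S,5S)-3-bromo-5-[(1R)-1-bromopropyl]oxolan-2-yl]-5-chloro-4-hydroxy-1,1-dimethoxyhexan-2-one | COC(OC)C(=O)C[C@@H](O)[C@@H](Cl)C[C@@H]1O[C@H]([C@H](Br)CC)C[C@@H]1Br
F7 | step 5 | (2R,4R,5S)-6-[(2S,3S,5S)-3-bromo-5-[(1R)-1-bromopropyl]oxolan-2-yl]-5-chloro-1,1-dimethoxyhexane-2,4-diol | COC(OC)[C@H](O)C[C@@H](O)[C@@H](Cl)C[C@@H]1O[C@H]([C@H](Br)CC)C[C@@H]1Br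
F8 | step 10 | (2R,3R,5R)-2-{[(2S,3S,5S)-3-bromo-5-[(1R)-1-bromopropyl]oxolan-2-yl]methyl}-5-[(1S)-1-hydroxyprop-2-yn-1-yl]oxolan-3-yl acetate | C#C[C@H](O)[C@H]1C[C@@H](OC(C)=O)[C@@H](C[C@@H]2O[C@H]([C@H](Br)CC)C[C@@H]2Br)O1
F9 | step 10 | (2R,3R,5R)-2-{[(2S,3S,5S)-3-bromo-5-[(1R)-1-bromopropyl]oxolan-2-yl]methyl}-5-(prop-2-ynoyl)oxolan-3-yl acetate | C#CC(=O)[C@H]1C[C@@H](OC(C)=O)[C@@H](C[C@@H]2O[C@H]([C@H](Br)CC)C[C@@H]2Br)O1
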